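**Plan**
1. Eudesmane numbering is used: ring A = C1–C5 and C10, ring B = C5–C10, C14 = methyl on C10, C15 on C4, C11–C13 = acrylate on C7. The retrosynthesis cuts the coumarate ester at C15–O, then C4–C15 and C11–C12 (both from enol triflates of a 4,11-diketone), then C7–C8 (aldol condensation), and last C9–C10 and C5–C6.
2. The last two cuts are possible because ring A with an oxygen on C4 is 3-methylcyclohex-2-enone in disguise: its β-carbon is the quaternary C10 and its α-carbon is C5, the two ring-A atoms that carry ring B.
3. Forward: ring A is bought. A copper-catalysed Grignard addition puts C9–C8 on C10, and the enolate so formed picks up C6–C7–C11–C13 at C5. Ring B then closes by aldol condensation (C7–C8).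
4. Hydrogenation and equilibration give the trans-fused 7-acetyl-4-ketone. Both ketones become enol triflates, the side-chain triflate is carbonylated to the acrylate, the ring triflate is hydroxymethylated (C15), and p-coumaric acid is attached last.
5. Stereochemistry: C10 comes from the chiral copper–carbene catalyst. C5 and C7 are set relative to C10 by hydrogenation and base equilibration and are locked when C4 and C11 become sp2. The (E)-alkene comes with p-coumaric acid.

Key step: step 4

Remark: the sense of induction of the carbene ligand is assigned by analogy with simple alkyl Grignard additions to the same enone, so the ligand enantiomer that gives the (3R)-enolate is used; the acetal Grignard reagent is assumed to tolerate dilution of its THF solution into Et2O.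

**Step 1**
Reactants: 1 2-(bromomethyl)-1,3-dioxolane
Product: 2 (1,3-dioxolan-2-ylmethyl)magnesium bromide
Conditions: Mg turnings, I2 (cat.), THF, 25–30 °C; titrated and used as a solution
Reagents that add atoms: magnesium, [Mg]
Why: Grignard formation by insertion of magnesium into the primary C–Br bond; the reagent is stabilised in THF by its ring oxygens and is also sold as a THF solution, so its preparation is routine.

**Step 2**
Reactants: 3 (1-bromovinyl)trimethylsilane; 4 acetaldehyde
Product: 6 3-(trimethylsilyl)but-3-en-2-ol, via 1-(trimethylsilyl)vinylmagnesium bromide 5 (not isolated)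
Conditions: Mg, THF, reflux; then MeCHO, 0 °C → rt; aq. NH4Cl
Reagents that add atoms: none
Why: Grignard formation from the α-silyl vinyl bromide and 1,2-addition to acetaldehyde; the carbinol centre is racemic and is removed in step 3.

**Step 3**
Reactants: 6 3-(trimethylsilyl)but-3-en-2-ol
Product: 7 3-(trimethylsilyl)but-3-en-2-one
Conditions: CrO3, H2SO4, acetone/H2O, 0 °C → rt
Reagents that add atoms: none
Why: Jones oxidation of the secondary allylic alcohol to the enone, the standard access to this acceptor; the vinylsilane tolerates the acidic medium.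

**Step 4**
Reactants: 8 3-methylcyclohex-2-en-1-one; 2 (1,3-dioxolan-2-ylmethyl)magnesium bromide; 7 3-(trimethylsilyl)but-3-en-2-one
Product: 11 (2R,3R)-3-(1,3-dioxolan-2-ylmethyl)-3-methyl-2-(3-oxobutyl)cyclohexan-1-one, via bromomagnesium enolate 9 (not isolated), via α-silyl diketone 10 (not isolated)
Conditions: Cu(OTf)2 (4 mol %), chiral 4,5-dihydroimidazolium salt (carbene precursor, 5 mol %), Et2O, 0 °C; 2 (1.2 equiv, added over 1 h), −30 → 0 °C; then 7 (1.5 equiv), −78 → −10 °C; aq. NH4Cl; crude adduct: Bu4NF, AcOH, THF, 0 °C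
Reagents that add atoms: none
Why: The Grignard reagent reduces Cu(OTf)2 and deprotonates the imidazolinium salt, giving a carbene-bound monovalent copper alkyl species that forms a π-complex with the C5=C10 double bond of 8, adds oxidatively to a trivalent copper intermediate and reductively eliminates to form C9–C10, leaving bromomagnesium enolate 9 with its double bond fixed between C4 and C5. This enolate adds to silyl enone 7 (Michael addition) to form C5–C6; the silicon stabilises the new enolate so that it neither transfers a proton nor adds to a second molecule of 7, and buffered fluoride then replaces silicon by hydrogen without exposing the 1,5-diketone to base. The closest known reaction types are the copper-catalysed asymmetric conjugate addition of Grignard reagents to 3-substituted cyclohexenones with trapping of the magnesium enolate, and the conjugate addition–α-silyl vinyl ketone sequence used in annulations. No ring is closed in this step. C10 is set by enantioface selection of the chiral carbene–copper catalyst; C5 is formed under substrate control (drawn trans to the acetal side chain) but stays epimerisable next to the C4 ketone and is not relied on. The step needs 1,4- rather than 1,2-addition of the Grignard reagent (secured by copper catalysis and slow addition), a single enolate regiochemistry (secured because the enolate is generated directly at C4–C5 under aprotic conditions) and mono-addition to the acceptor (secured by the α-silyl group).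

**Step 5**
Reactants: 11 (2R,3R)-3-(1,3-dioxolan-2-ylmethyl)-3-methyl-2-(3-oxobutyl)cyclohexan-1-one
Product: 14 (4aR,8aR)-7-acetyl-4a-methyl-3,4,4a,5,8,8a-hexahydronaphthalen-1(2H)-one, via keto aldehyde 12 (not isolated), via ketol 13 (not isolated)
Conditions: 2 M HCl, THF, 50 °C
Reagents that add atoms: none
Why: Aqueous acid hydrolyses the dioxolane, and the more substituted enol of the methyl ketone (C7) attacks the freed, far more electrophilic aldehyde (C8) in a 6-enolexo intramolecular aldol addition whose ketol dehydrates irreversibly to the conjugated enone, whereas the aldol modes onto the hindered ring ketone are slower and reversible; C5 can epimerise here and is not yet defined.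

**Step 6**
Reactants: 14 (4aR,8aR)-7-acetyl-4a-methyl-3,4,4a,5,8,8a-hexahydronaphthalen-1(2H)-one
Product: 16 (4aR,7R,8aR)-7-acetyl-4a-methyloctahydronaphthalen-1(2H)-one, via saturated diketone epimer mixture 15 (not isolated)
Conditions: H2 (1 atm), Pd/C, EtOAc, rt; then NaOMe (0.2 equiv), MeOH, rt
Reagents that add atoms: none
Why: Heterogeneous syn-hydrogenation saturates the enone C7=C8 bond without touching the ketones, and methoxide then epimerises both carbonyl-flanked centres (C5 and C7) toward the trans-fused diastereomer with the acetyl group equatorial (thermodynamic control); because the angular methyl group narrows the usual trans preference of 1-decalones, cis-fused material separated here is returned to the same base treatment.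

**Step 7**
Reactants: 16 (4aR,7R,8aR)-7-acetyl-4a-methyloctahydronaphthalen-1(2H)-one
Product: 17 (4aR,7R,8aR)-4a-methyl-7-{1-[(trifluoromethanesulfonyl)oxy]ethenyl}-3,4,4a,5,6,7,8,8a-octahydronaphthalen-1-yl trifluoromethanesulfonate
Conditions: KN(SiMe3)2 (2.3 equiv), THF, −78 °C; PhNTf2 (2.3 equiv), −78 → 0 °C
Reagents that add atoms: N-phenylbis(trifluoromethanesulfonimide), O=S(=O)(N(c1ccccc1)S(=O)(=O)C(F)(F)F)C(F)(F)F
Why: Kinetic deprotonation by the hindered amide takes the least hindered α-hydrogens (the acetyl CH3 and C3-H2, not the tertiary C7-H or C5-H), and O-sulfonylation of both potassium enolates (enol triflate formation) leaves C5 and C7 no longer α to a carbonyl group, so both are locked.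

**Step 8**
Reactants: 17 (4aR,7R,8aR)-4a-methyl-7-{1-[(trifluoromethanesulfonyl)oxy]ethenyl}-3,4,4a,5,6,7,8,8a-octahydronaphthalen-1-yl trifluoromethanesulfonate
Product: 18 methyl 2-[(2R,4aS,8aR)-4a-methyl-8-[(trifluoromethanesulfonyl)oxy]-1,2,3,4,4a,5,6,8a-octahydronaphthalen-2-yl]prop-2-enoate
Conditions: Pd(OAc)2 (5 mol %), PPh3 (10 mol %), CO (1 atm), MeOH, Et3N, DMF, 0 °C → rt; stopped when 17 is consumed
Reagents that add atoms: carbon monoxide, [C-]#[O+]; methanol, CO
Why: Palladium-catalysed alkoxycarbonylation of an enol triflate: zerovalent palladium binds the C=C bond before it inserts into the C–O bond, and the terminal 1,1-disubstituted alkene of the side chain is a much better ligand than the trisubstituted ring alkene flanked by the ring-fusion carbon, so the acyclic triflate should react first and the ring triflate be kept for step 9.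

**Step 9**
Reactants: 18 methyl 2-[(2R,4aS,8aR)-4a-methyl-8-[(trifluoromethanesulfonyl)oxy]-1,2,3,4,4a,5,6,8a-octahydronaphthalen-2-yl]prop-2-enoate
Product: 19 methyl 2-[(2R,4aR,8aR)-8-(hydroxymethyl)-4a-methyl-1,2,3,4,4a,5,6,8a-octahydronaphthalen-2-yl]prop-2-enoate
Conditions: Bu3SnCH2OH, Pd(PPh3)4 (10 mol %), LiCl (3 equiv), BHT (cat.), 1,4-dioxane, 95 °C
Reagents that add atoms: (tributylstannyl)methanol, OC[Sn](CCCC)(CCCC)CCCC
Why: Stille coupling of the remaining enol triflate with the hydroxymethyl stannane, LiCl converting the palladium triflate intermediate into the chloride before transmetalation, installs C15 as the allylic alcohol without touching the acrylate or C5.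

**Step 10**
Reactants: 19 methyl 2-[(2R,4aR,8aR)-8-(hydroxymethyl)-4a-methyl-1,2,3,4,4a,5,6,8a-octahydronaphthalen-2-yl]prop-2-enoate; 20 (2E)-3-(4-hydroxyphenyl)prop-2-enoic acid
Product: 21 methyl 2-[(2R,4aR,8aR)-8-({[(2E)-3-(4-hydroxyphenyl)prop-2-enoyl]oxy}methyl)-4a-methyl-1,2,3,4,4a,5,6,8a-octahydronaphthalen-2-yl]prop-2-enoate
Conditions: PPh3, DIAD, THF, 0 °C → rt
Reagents that add atoms: none
Why: Mitsunobu esterification: the alkoxyphosphonium ion of the primary allylic alcohol is displaced by the carboxylate, which is far more acidic than the phenol and therefore the competent nucleophile, so p-coumaric acid can be used unprotected with its (E)-alkene retained.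

**Compound list**
1 | 2-(bromomethyl)-1,3-dioxolane | BrCC1OCCO1 | starting material
2 | (1,3-dioxolan-2-ylmethyl)magnesium bromide | Br[Mg]CC1OCCO1 | intermediate
3 | (1-bromovinyl)trimethylsilane | C=C(Br)[Si](C)(C)C | starting material
4 | acetaldehyde | CC=O | starting material
5 | 1-(trimethylsilyl)vinylmagnesium bromide | C=C([Mg]Br)[Si](C)(C)C | intermediate
6 | 3-(trimethylsilyl)but-3-en-2-ol (racemic) | CC(O)C(=C)[Si](C)(C)C | intermediate
7 | 3-(trimethylsilyl)but-3-en-2-one | CC(=O)C(=C)[Si](C)(C)C | intermediate
8 | 3-methylcyclohex-2-en-1-one | CC1=CC(=O)CCC1 | starting material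
9 | bromomagnesium (3R)-3-(1,3-dioxolan-2-ylmethyl)-3-methylcyclohex-1-en-1-olate | Br[Mg]OC1=C[C@@](C)(CC2OCCO2)CCC1 | intermediate
10 | (2R,3R)-3-(1,3-dioxolan-2-ylmethyl)-3-methyl-2-[3-oxo-2-(trimethylsilyl)butyl]cyclohexan-1-one (epimers at the silyl-bearing carbon) | O1CCOC1C[C@@]2(C)CCCC(=O)[C@@H]2CC(C(C)=O)[Si](C)(C)C | intermediate
11 | (2R,3R)-3-(1,3-dioxolan-2-ylmethyl)-3-methyl-2-(3-oxobutyl)cyclohexan-1-one (C2 epimer may accompany it; both converge in step 6) | O1CCOC1C[C@@]2(C)CCCC(=O)[C@@H]2CCC(C)=O | intermediate
12 | 2-[(1R,2R)-1-methyl-3-oxo-2-(3-oxobutyl)cyclohexyl]acetaldehyde | O=CC[C@@]1(C)CCCC(=O)[C@@H]1CCC(C)=O | intermediate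
13 | (4aR,8aR)-7-acetyl-6-hydroxy-4a-methyloctahydronaphthalen-1(2H)-one (mixture at C6 and C7) | CC(=O)C1C(O)C[C@@]2(C)CCCC(=O)[C@@H]2C1 | intermediate
14 | (4aR,8aR)-7-acetyl-4a-methyl-3,4,4a,5,8,8a-hexahydronaphthalen-1(2H)-one (C8a still epimerisable) | CC(=O)C1=CC[C@@]2(C)CCCC(=O)[C@@H]2C1 | intermediate
15 | (4aR)-7-acetyl-4a-methyloctahydronaphthalen-1(2H)-one (mixture of C7 and C8a epimers) | CC(=O)C1CC[C@@]2(C)CCCC(=O)C2C1 | intermediate
16 | (4aR,7R,8aR)-7-acetyl-4a-methyloctahydronaphthalen-1(2H)-one (trans-fused, acetyl equatorial) | CC(=O)[C@@H]1CC[C@@]2(C)CCCC(=O)[C@@H]2C1 | intermediate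
17 | (4aR,7R,8aR)-4a-methyl-7-{1-[(trifluoromethanesulfonyl)oxy]ethenyl}-3,4,4a,5,6,7,8,8a-octahydronaphthalen-1-yl trifluoromethanesulfonate | C=C(OS(=O)(=O)C(F)(F)F)[C@@H]1CC[C@@]2(C)CCC=C(OS(=O)(=O)C(F)(F)F)[C@@H]2C1 | intermediate
18 | methyl 2-[(2R,4aS,8aR)-4a-methyl-8-[(trifluoromethanesulfonyl)oxy]-1,2,3,4,4a,5,6,8a-octahydronaphthalen-2-yl]prop-2-enoate | C=C(C(=O)OC)[C@@H]1CC[C@@]2(C)CCC=C(OS(=O)(=O)C(F)(F)F)[C@@H]2C1 | intermediate
19 | methyl 2-[(2R,4aR,8aR)-8-(hydroxymethyl)-4a-methyl-1,2,3,4,4a,5,6,8a-octahydronaphthalen-2-yl]prop-2-enoate | C=C(C(=O)OC)[C@@H]1CC[C@@]2(C)CCC=C(CO)[C@@H]2C1 | intermediate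
20 | (2E)-3-(4-hydroxyphenyl)prop-2-enoic acid (p-coumaric acid) | O=C(O)/C=C/c1ccc(O)cc1 | starting material
21 | methyl 2-[(2R,4aR,8aR)-8-({[(2E)-3-(4-hydroxyphenyl)prop-2-enoyl]oxy}methyl)-4a-methyl-1,2,3,4,4a,5,6,8a-octahydronaphthalen-2-yl]prop-2-enoate | C=C(C(=O)OC)[C@@H]1CC[C@@]2(C)CCC=C(COC(=O)/C=C/c3ccc(O)cc3)[C@@H]2C1 | target

**Step count**
Total steps: 10. Longest linear sequence: 9 steps (from 3 through steps 2–10).

**Steps most likely to fail**

Step 8. The risk is loss of site selectivity in the oxidative addition, so that the ring triflate is carbonylated as well as, or instead of, the side-chain triflate. The fallback sets out from 17 and comes back at 19; it tells the two triflates apart by elimination chemistry instead of by palladium. LiN(iPr)2 (THF, −78 °C) would convert only the 1-substituted ethenyl triflate, which has a vinylic hydrogen anti to the leaving group, into the terminal alkyne (4aS,7R,8aR)-7-ethynyl-4a-methyl-3,4,4a,5,6,7,8,8a-octahydronaphthalen-1-yl trifluoromethanesulfonate F1; the cyclohexenyl triflate cannot eliminate. Stille coupling of F1 with (tributylstannyl)methanol under the conditions of step 9 would give [(4aR,7R,8aR)-7-ethynyl-4a-methyl-3,4,4a,5,6,7,8,8a-octahydronaphthalen-1-yl]methanol F2. Markovnikov-selective methoxycarbonylation of the terminal alkyne (Pd(OAc)2, 2-pyridyldiphenylphosphine, MeSO3H, CO, MeOH) would then build the 2-substituted acrylate and give 19.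

Step 6. The risk is an insufficient thermodynamic bias at the ring fusion: the angular methyl group brings the cis-fused 4-ketones close in energy to the trans-fused one, and epimerisation at C7 is coupled to it, so equilibration may stop at a mixture. The fallback sets out from 14 and comes back at 19; it fixes C5 by a dynamic kinetic olefination and needs neither the site-selective carbonylation nor the tin reagent.
- RhCl(PPh3)3-catalysed 1,4-hydrosilylation of the enone with Et3SiH would mask the acetyl group, leaving the ring ketone free, as (4aR)-4a-methyl-7-[1-(triethylsilyloxy)ethylidene]octahydronaphthalen-1(2H)-one F3.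
- Wittig methylenation with Ph3P=CH2 in THF/DMSO at 50 °C, where C5 epimerises and the less hindered trans-fused ketone should be consumed faster, would give triethyl({1-[(4aR,8aS)-4a-methyl-8-methylideneoctahydronaphthalen-2(1H)-ylidene]ethyl}oxy)silane F4.
- Bu4NF/AcOH and then NaOMe/MeOH would free the acetyl group and place it equatorial (only C7 can now epimerise), giving 1-[(2R,4aR,8aS)-4a-methyl-8-methylidenedecahydronaphthalen-2-yl]ethan-1-one F5.
- KN(SiMe3)2 and PhNTf2 would give the single enol triflate 1-[(2R,4aR,8aS)-4a-methyl-8-methylidenedecahydronaphthalen-2-yl]ethenyl trifluoromethanesulfonate F6.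
- Carbonylation as in step 8 would give methyl 2-[(2R,4aR,8aS)-4a-methyl-8-methylidenedecahydronaphthalen-2-yl]prop-2-enoate F7.
- A singlet-oxygen ene reaction (O2, hν, tetraphenylporphyrin, CH2Cl2) would move the exocyclic double bond into the ring and oxygenate C15, giving methyl 2-[(2R,4aR,8aR)-8-(hydroperoxymethyl)-4a-methyl-1,2,3,4,4a,5,6,8a-octahydronaphthalen-2-yl]prop-2-enoate F8, which PPh3 would reduce to 19.

Step 4. The risk is inefficient capture of the hindered bromomagnesium enolate: surplus Grignard reagent and copper species may consume the silyl enone, and proton exchange may return the simple conjugate adduct. The fallback sets out from enolate 9 and comes back at 10, and so at 11; it separates the two bond formations. Enolate 9 would be silylated in the flask (Me3SiCl, Et3N) and isolated as trimethyl{[(3R)-3-(1,3-dioxolan-2-ylmethyl)-3-methylcyclohex-1-en-1-yl]oxy}silane F9. MeLi in THF would regenerate the enolate regiospecifically as lithium (3R)-3-(1,3-dioxolan-2-ylmethyl)-3-methylcyclohex-1-en-1-olate F10, free of copper and Grignard reagent. Addition of 7 at −78 °C, the classical lithium enolate–α-silyl vinyl ketone protocol, would give 10, which is desilylated to 11 as in step 4.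

**Further compounds**
F1 | step 8 | (4aS,7R,8aR)-7-ethynyl-4a-methyl-3,4,4a,5,6,7,8,8a-octahydronaphthalen-1-yl trifluoromethanesulfonate | C#C[C@@H]1CC[C@@]2(C)CCC=C(OS(=O)(=O)C(F)(F)F)[C@@H]2C1
F2 | step 8 | [(4aR,7R,8aR)-7-ethynyl-4a-methyl-3,4,4a,5,6,7,8,8a-octahydronaphthalen-1-yl]methanol | C#C[C@@H]1CC[C@@]2(C)CCC=C(CO)[C@@H]2C1
F3 | step 6 | (4aR)-4a-methyl-7-[1-(triethylsilyloxy)ethylidene]octahydronaphthalen-1(2H)-one (C8a epimers, E/Z mixture) | CC(O[Si](CC)(CC)CC)=C1CC[C@@]2(C)CCCC(=O)C2C1
F4 | step 6 | triethyl({1-[(4aR,8aS)-4a-methyl-8-methylideneoctahydronaphthalen-2(1H)-ylidene]ethyl}oxy)silane (E/Z mixture) | CC(O[Si](CC)(CC)CC)=C1CC[C@@]2(C)CCCC(=C)[C@@H]2C1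
F5 | step 6 | 1-[(2R,4aR,8aS)-4a-methyl-8-methylidenedecahydronaphthalen-2-yl]ethan-1-one | CC(=O)[C@@H]1CC[C@@]2(C)CCCC(=C)[C@@H]2C1
F6 | step 6 | 1-[(2R,4aR,8aS)-4a-methyl-8-methylidenedecahydronaphthalen-2-yl]ethenyl trifluoromethanesulfonate | C=C(OS(=O)(=O)C(F)(F)F)[C@@H]1CC[C@@]2(C)CCCC(=C)[C@@H]2C1
F7 | step 6 | methyl 2-[(2R,4aR,8aS)-4a-methyl-8-methylidenedecahydronaphthalen-2-yl]prop-2-enoate | C=C(C(=O)OC)[C@@H]1CC[C@@]2(C)CCCC(=C)[C@@H]2C1
F8 | step 6 | methyl 2-[(2R,4aR,8aR)-8-(hydroperoxymethyl)-4a-methyl-1,2,3,4,4a,5,6,8a-octahydronaphthalen-2-yl]prop-2-enoate | C=C(C(=O)OC)[C@@H]1CC[C@@]2(C)CCC=C(COO)[C@@H]2C1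
F9 | step 4 | trimethyl{[(3R)-3-(1,3-dioxolan-2-ylmethyl)-3-methylcyclohex-1-en-1-yl]oxy}silane | C[Si](C)(C)OC1=C[C@@](C)(CC2OCCO2)CCC1
F10 | step 4 | lithium (3R)-3-(1,3-dioxolan-2-ylmethyl)-3-methylcyclohex-1-en-1-olate | [Li]OC1=C[C@@](C)(CC2OCCO2)CCC1
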